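The data are simulated on assumed constants; scatter was added.

Thursday's flask, a racemate of left-handed and right-handed substrate with partner and a single-handed catalyst, was slow: after 50.0 min it held only 13.5% product. So both substrates stood near their charge, and the ratio of the two products read as the selectivity factor s, 2.86, a rough reading with 1 percentage point of scatter on 3.5%.

| flask | left-handed substrate | right-handed substrate | partner | precatalyst | remark | time |
|---|---|---|---|---|---|---|
| Thursday's | 0.50 M | 0.50 M | 2.5 equiv | 0.2 mol% | the very flask that is asked about, followed so far |  |
| flask | 0.50 M | 0.50 M | 2.50 equiv | 0.2 mol% |  | 3.0 h |

Thursday's run (percent of the left-handed substrate and right-handed substrate together charged)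

| time / min | left-handed product / % | right-handed product / % | left-handed substrate / % |
|---|---|---|---|
| 6.00 | 2.0 | 0 | 49.1 |
| 20.0 | 2.8 | 3.2 | 46.5 |
| 40.0 | 6.8 | 1.5 | 43.3 |
| 50.0 | 10.0 | 3.5 | 42.7 |

(each reading ± 1 percentage point)

- left-handed product and right-handed product together, in percent of the left-handed substrate and right-handed substrate charged together, at 3.0 h
- excess of left-handed product over right-handed product in the product at 3.0 h
- whether the exchange between left-handed substrate and right-handed substrate keeps pace with the reaction: how far the product's excess at 3.0 h gets from its value without exchange to its value with instant exchange (above 80% keeps pace, below 20% hardly takes part, else lags behind)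

- catalyst is single-handed; left-handed substrate and right-handed substrate are mirror images of each other, charged as a racemate, each of them at the stated concentration
- an excess is the difference of the two amounts in percent of their sum
- an excess is below zero if the other one leads

I solved two extreme versions of this flask. With instant exchange the substrates stay equal, so the excess holds at s less one over s plus one, the ceiling excess 48.1%, and first-order decay gives 40.7% yield. With no exchange, each substrate decays at its own Thursday pace, the left-handed to 44.8% of its charge and the right-handed to 77.0%. That gives 39.1% yield and a lower excess, 41.2%. Exchange refills the faster-used substrate, so the real flask lies between these. Thursday's left-handed substrate at 50.0 min sat 83.1% of the way from the one extreme to the other, above the 80% line, which at face value reads as keeping pace. But that share divides readings with 1 point of scatter each by a product difference of 6.5 points, so it could lie on either side of the line and left the pace undecided between keeping pace and lagging behind; taking it as it stood, I put the excess at 47.0%. I then went round again: assuming one partner per turn, that first yield takes a third of the partner, and a rate following c(partner) runs on average at 0.833 of its start, giving 35.3%.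

The forecast said 38%, 44% and lags behind, on the view that “exchange seems to be real but partial”; its yield stood above mine and its excess below.

    left-handed substrate ⇌ right-handed substrate (k = 2.40 × 10⁻⁴ s⁻¹)
    partner ⇌ dormant form (K = 0.250, k = 1.60 × 10⁻⁴ s⁻¹)
    partner + catalyst + left-handed substrate → catalyst + left-handed product (k = 0.0840 L² mol⁻² s⁻¹)
    partner + catalyst + right-handed substrate → catalyst + right-handed product (k = 0.0290 L² mol⁻² s⁻¹)
    partner + precatalyst → catalyst + spent reagent (k = 0.00400 L mol⁻¹ s⁻¹)
    2 partner → homo dimer (k = 5.30 × 10⁻⁵ L mol⁻¹ s⁻¹)

The flask gave 29.7% and 46.5%, 1.6 points under the ceiling; the exchange lags behind, at 67% of the way. At 0.703 h left-handed substrate went to product at a quarter of the forward rate of its turning into right-handed substrate. At 3.00 h the flask held 34.3% left-handed against 36.0% right-handed substrate. The neighbour with 0.8 mol% precatalyst reached 64.2%, and its excess of 42.1% stood 6.0 points under the ceiling.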